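**Plan**

- Locants: ring C1 (CH bearing the side chain), C2 (OAc), C3 (OAng), C4 (C(Me)OH), C5 (CHCl), C6 (CH2); chain C7 (carbon bearing =CH2), C8 (CHOAng), C9, C10/C11 (epoxide).
- Cuts, in retrosynthetic order: the three esters and the C10–C11 epoxide oxygen; C7–C8 (alkenyl triflate plus 4-methylpent-3-enal); C5–Cl and C4–O (back to the C4=C5 alkene); the ring bond C4=C5 (metathesis); C1–C6 (enolate allylation); this leads to 2-deoxy-D-ribose.
- Enabling feature: C2–O and C3–O are the erythro diol of the sugar, and C7 on C1 is cis-1,3 to the C3 oxygen. C7, C1, C2, C3 and that oxygen therefore form a γ-lactone whose cis allyl (on C1) and isopropenyl (on C3) arms are joined as C4=C5, giving a 6-oxabicyclo[3.2.1]octenone.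
- Forward order: γ-lactone from the sugar; six-membered carbocycle closed across it; lactone opened; ring epoxide and chlorohydrin; side chain joined at C7; esters; side-chain epoxide last.
- Stereochemistry: C2 and C3 from 2-deoxy-D-ribose; C1 by enolate allylation anti to the C2 silyloxy group; C4 and C5 by C3-OH-directed epoxidation and invertive chloride opening; C8 by CBS reduction; C10 by Shi epoxidation with the L-fructose-derived ketone.

Key step: step 9

Remark: 1 is drawn open-chain but reacts as its cyclic hemiacetal; 9 and 23 are carried on as mixtures of epimers at the new carbinol carbon, which the next oxidation removes; the L-fructose-derived Shi ketone is taken as available (made from L-sorbose as its enantiomer is from D-fructose). TBS = tert-butyldimethylsilyl; the locants of the plan are used for all intermediates.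

**Step 1**
Reactants: 1 2-deoxy-D-ribose
Product: 2 2-deoxy-D-ribono-1,4-lactone, (4S,5R)-4-hydroxy-5-(hydroxymethyl)oxolan-2-one
Conditions: Br2, H2O, rt
Reagents that add atoms: none
Why: Bromine-water oxidation of an aldose turns the cyclic hemiacetal into the γ-lactone and leaves the two carbinol stereocentres (the future C2 and C3) untouched.

**Step 2**
Reactants: 2 2-deoxy-D-ribono-1,4-lactone
Product: 3 (4S,5R)-4-(tert-butyldimethylsilyloxy)-5-[(tert-butyldimethylsilyloxy)methyl]oxolan-2-one
Conditions: TBSCl, imidazole, DMF, rt
Reagents that add atoms: tert-butyldimethylsilyl chloride, CC(C)(C)[Si](C)(C)Cl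
Why: Imidazole-promoted silylation of both hydroxyls gives a base-stable lactone whose bulky secondary silyl ether will steer the alkylation that follows.

**Step 3**
Reactants: 3 bis-silyl lactone; 4 allyl bromide
Product: 6 (3S,4S,5R)-3-allyl-4-(tert-butyldimethylsilyloxy)-5-[(tert-butyldimethylsilyloxy)methyl]oxolan-2-one, via lithium enolate 5 (not isolated)
Conditions: LDA, THF, −78 °C; then 4, −78 to −40 °C
Reagents that add atoms: none
Why: Alkylation of a lactone lithium enolate, in which allyl bromide adds to the face opposite the adjacent silyloxy group, so that C1 is set with the allyl group trans to C2–O and therefore cis to the C3 arm.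

**Step 4**
Reactants: 6 allyl bis-silyl lactone
Product: 7 (3S,4S,5R)-3-allyl-4-(tert-butyldimethylsilyloxy)-5-(hydroxymethyl)oxolan-2-one
Conditions: TFA/H2O/THF (1:1:4), 0 °C
Reagents that add atoms: none
Why: Acid-catalysed desilylation is much faster at the unhindered primary silyl ether than at the flanked secondary one, a selectivity well established for bis-silylated deoxyribose derivatives.

**Step 5**
Reactants: 7 primary alcohol
Product: 8 (2S,3S,4S)-4-allyl-3-(tert-butyldimethylsilyloxy)-5-oxooxolane-2-carbaldehyde
Conditions: Dess–Martin periodinane, CH2Cl2, 0 °C to rt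
Reagents that add atoms: none
Why: Dess–Martin oxidation works under neutral, non-aqueous conditions, so the aldehyde should form without epimerisation at the oxygen-bearing α-carbon or β-elimination of the silyloxy group, and it is used crude.

**Step 6**
Reactants: 8 lactone aldehyde
Product: 9 5-(1-hydroxyethyl) lactone, (3S,4S)-3-allyl-4-(tert-butyldimethylsilyloxy)-5-(1-hydroxyethyl)oxolan-2-one with the ring configuration of 7, both carbinol epimers
Conditions: MeMgBr, THF, −78 °C
Reagents that add atoms: methylmagnesium bromide, C[Mg]Br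
Why: Grignard addition to the aldehyde, which at −78 °C is far more electrophilic than the lactone carbonyl; the new carbinol centre needs no control because it is oxidised in the next step.

**Step 7**
Reactants: 9 secondary alcohol
Product: 10 (3S,4S,5S)-5-acetyl-3-allyl-4-(tert-butyldimethylsilyloxy)oxolan-2-one
Conditions: Dess–Martin periodinane, CH2Cl2, rt
Reagents that add atoms: none
Why: Dess–Martin oxidation of the secondary alcohol gives the methyl ketone under non-basic conditions that leave the adjacent oxygen-bearing stereocentre intact.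

**Step 8**
Reactants: 10 methyl ketone
Product: 11 (3S,4S,5R)-3-allyl-4-(tert-butyldimethylsilyloxy)-5-(prop-1-en-2-yl)oxolan-2-one (allyl and isopropenyl cis, silyloxy trans to both)
Conditions: Zn, CH2Br2, TiCl4, THF (reagent pre-formed at 5 °C); then 10, CH2Cl2, 0 °C to rt
Reagents that add atoms: dibromomethane, BrCBr
Why: Takai–Lombardo methylenation uses a non-basic gem-dimetallic reagent that converts the ketone into the 1,1-disubstituted alkene without enolising the epimerisable C3 centre and without attacking the lactone.

**Step 9 (key step)**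
Reactants: 11 2-allyl-4-isopropenyl γ-lactone
Product: 12 (1S,5R,8S)-8-(tert-butyldimethylsilyloxy)-4-methyl-6-oxabicyclo[3.2.1]oct-3-en-7-one
Conditions: second-generation Grubbs catalyst (5–10 mol %), toluene (0.005 M), 80 °C, argon sparge
Reagents that add atoms: none
Why: The ruthenium benzylidene first exchanges onto the unhindered allyl terminus, and the new alkylidene adds across the 1,1-disubstituted isopropenyl alkene in a [2+2] cycloaddition whose cycloreversion releases the trisubstituted C4=C5 alkene, ethene being swept out. The closest known reaction type is ring-closing olefin metathesis of cis-1,3-dialkenyl five-membered rings to bicyclo[3.2.1]octenes. The carbocycle closes as the three-carbon bridge (C4, C5, C6) over the lactone, giving a 6-oxabicyclo[3.2.1]oct-3-en-7-one, a ring system familiar from halolactonisation chemistry and not prohibitively strained. No stereocentre is formed, and C1, C2 and C3 pass through unchanged. The step needs ring closure to outrun cross-metathesis of the allyl group; this is secured by high dilution, by removal of ethene and above all by the cis relation of the two alkenyl arms, which can both sit pseudo-axial on the lactone envelope while the silyloxy group lies on the other face.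

**Step 10**
Reactants: 12 bridged bicyclic lactone
Product: 13 cyclohex-4-ene Weinreb amide: C1 C(=O)N(Me)OMe, C2 OTBS and C3 OH all cis, C4 methyl, C4=C5
Conditions: MeNH(OMe)·HCl, AlMe3, CH2Cl2, 0 °C to rt
Reagents that add atoms: N,O-dimethylhydroxylamine hydrochloride, CNOC.Cl
Why: Weinreb aminolysis of a lactone with the aluminium amide cleaves the acyl–oxygen bond of the strained bridge, so the C3–O bond keeps its configuration and the allylic C3 hydroxyl is set free.

**Step 11**
Reactants: 13 hydroxy Weinreb amide
Product: 14 epoxy alcohol: C4–C5 epoxide cis to the C3 hydroxyl (and to the C1 and C2 substituents), otherwise as 13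
Conditions: VO(acac)2 (cat.), t-BuOOH, CH2Cl2, 0 °C to rt
Reagents that add atoms: tert-butyl hydroperoxide, CC(C)(C)OO
Why: Hydroxyl-directed epoxidation of a cyclic allylic alcohol, in which the vanadium-bound C3 alkoxide delivers the peroxide oxygen to the alkene face on which it sits, sets C4 and C5 with the epoxide cis to C3–OH although that face is the more crowded one.

**Step 12**
Reactants: 14 epoxy alcohol
Product: 15 chlorohydrin: C5 Cl trans to the tertiary C4 OH, C4 OH cis to C3 OH, C2 OTBS, C1 Weinreb amide
Conditions: Ti(OiPr)4, Et2NH·HCl, CH2Cl2, rt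
Reagents that add atoms: diethylamine hydrochloride, CCNCC.Cl
Why: Ti(OiPr)4-mediated opening of a 2,3-epoxy alcohol at the carbon remote from the carbinol, in which chloride attacks C5 in SN2 fashion with inversion through the trans-diaxial chair that keeps the C1 amide equatorial, while cation character at C4 is disfavoured by the adjacent C3–O bond.

**Step 13**
Reactants: 15 chlorohydrin diol
Product: 16 C3/C4 acetonide of 15 (cis-fused 2,2-dimethyl-1,3-dioxolane on C3–O and C4–O)
Conditions: 2-methoxypropene, PPTS (cat.), CH2Cl2, 0 °C to rt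
Reagents that add atoms: 2-methoxypropene, COC(C)=C
Why: Acid-catalysed ketalisation of the cis secondary/tertiary diol masks both hydroxyls, so that no alkoxide can displace the neighbouring chloride in the basic steps that follow.

**Step 14**
Reactants: 16 acetonide Weinreb amide
Product: 17 methyl ketone: C1 acetyl, otherwise as 16
Conditions: MeMgBr, THF, 0 °C
Reagents that add atoms: methylmagnesium bromide, C[Mg]Br
Why: Weinreb ketone synthesis, in which the magnesium-chelated tetrahedral adduct survives until work-up and so prevents over-addition, with C1 not epimerised because its acyl group is equatorial.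

**Step 15**
Reactants: 17 methyl ketone
Product: 19 alkenyl triflate: C7 bearing =CH2 and OSO2CF3, otherwise as 17, via potassium enolate 18 (not isolated)
Conditions: KHMDS, PhNTf2, THF, −78 °C
Reagents that add atoms: N-phenylbis(trifluoromethanesulfonimide), O=S(=O)(N(c1ccccc1)S(=O)(=O)C(F)(F)F)C(F)(F)F
Why: Kinetic deprotonation by the hindered amide base occurs at the methyl group, not at the tertiary C1–H, and O-sulfonylation of the enolate gives the 1,1-disubstituted enol triflate, the neopentyl-type secondary chloride being inert at −78 °C.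

**Step 16**
Reactants: 20 4-methylpent-3-en-1-ol
Product: 21 4-methylpent-3-enal
Conditions: Dess–Martin periodinane, CH2Cl2, 0 °C (solution used directly)
Reagents that add atoms: none
Why: Dess–Martin oxidation gives the volatile β,γ-unsaturated aldehyde under neutral conditions that should not move the alkene into conjugation.

**Step 17**
Reactants: 19 alkenyl triflate; 21 4-methylpent-3-enal
Product: 23 allylic alcohol: C7(=CH2)–C8H(OH)–CH2–CH=CMe2 on C1, both C8 epimers, via alkenylchromium dichloride 22 (not isolated)
Conditions: CrCl2, NiCl2 (cat.), DMF, rt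
Reagents that add atoms: none
Why: Nozaki–Hiyama–Kishi coupling, in which zerovalent nickel formed from NiCl2 inserts into the alkenyl C–O bond and hands the alkenyl group to chromium, whose trivalent alkenyl species adds to the aldehyde under non-basic conditions that spare the enolisable aldehyde, the acetonide and the alkyl chloride; C8 is formed without control and is corrected in steps 18 and 19.

**Step 18**
Reactants: 23 allylic alcohol mixture
Product: 24 enone: C7(=CH2)–C8(=O)–CH2–CH=CMe2 on C1
Conditions: Dess–Martin periodinane, CH2Cl2, 0 °C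
Reagents that add atoms: none
Why: Dess–Martin oxidation of the allylic alcohol merges both C8 epimers into one enone under conditions mild enough not to shift the β,γ-alkene, and the product is reduced at once.

**Step 19**
Reactants: 24 enone
Product: 25 (8S)-allylic alcohol, otherwise as 23
Conditions: (R)-2-methyl-CBS-oxazaborolidine, catecholborane, toluene, −78 °C
Reagents that add atoms: none
Why: Corey–Bakshi–Shibata reduction, in which the α-branched alkenyl group acts as the large ketone substituent and the prenyl-bearing CH2 as the small one, so that the (R)-oxazaborolidine delivers hydride to give the (8S)-carbinol under catalyst control, catecholborane leaving the alkenes untouched.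

**Step 20**
Reactants: 25 acetonide alcohol
Product: 26 triol: C3 OH, C4 OH and C8 OH free, C2 OTBS, C5 Cl
Conditions: AcOH/H2O (4:1), 40 °C
Reagents that add atoms: none
Why: Mild aqueous-acid hydrolysis of the cis-fused acetonide, under which the hindered secondary silyl ether, the allylic alcohol and the trisubstituted alkene should survive.

**Step 21**
Reactants: 26 triol
Product: 27 bis-angelate: (Z)-2-methylbut-2-enoates on C3–O and C8–O, tertiary C4 OH free, C2 OTBS
Conditions: angelic acid, 2,4,6-trichlorobenzoyl chloride, Et3N, toluene, rt; then 26, 80 °C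
Reagents that add atoms: angelic acid, C/C=C(/C)C(=O)O
Why: Yamaguchi-type esterification through the mixed 2,4,6-trichlorobenzoic anhydride without a nucleophilic catalyst, the protocol known to transfer the angeloyl group without Z-to-E isomerisation, acylates both secondary hydroxyls and leaves the tertiary C4 hydroxyl alone.

**Step 22**
Reactants: 27 bis-angelate silyl ether
Product: 28 C2 alcohol: as 27 with C2 OH free
Conditions: HF·pyridine, pyridine, THF, 0 °C to rt
Reagents that add atoms: none
Why: Fluoride-driven desilylation under buffered, weakly acidic conditions generates no alkoxide, so neither migration of the C3 angelate nor closure of the chlorohydrin to an epoxide should occur.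

**Step 23**
Reactants: 28 C2 alcohol
Product: 29 C2 acetate: as the target but with the C10=C11 alkene in place of the epoxide
Conditions: Ac2O, pyridine, DMAP (cat.), CH2Cl2, 0 °C
Reagents that add atoms: acetic anhydride, CC(=O)OC(C)=O
Why: DMAP-catalysed acetylation is fast at the secondary C2 hydroxyl and, at 0 °C with limited anhydride, slow at the tertiary C4 hydroxyl.

**Step 24**
Reactants: 29 triene triester
Product: 30 CNP0313121.1, (1R,2S,3S,4S,5S,8S,10S) in the locants of the plan
Conditions: L-fructose-derived Shi ketone (3 equiv), KHSO5 (as its triple salt 2KHSO5·KHSO4·K2SO4), NaHCO3, MeCN/dimethoxymethane/H2O, pH about 8, 0 °C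
Reagents that add atoms: potassium peroxymonosulfate, [K+].[O-]S(=O)(=O)OO
Why: Shi asymmetric epoxidation, in which the chiral dioxirane transfers oxygen through a spiro transition state to the electron-rich trisubstituted C10=C11 alkene and sets C10 as S under reagent control, while the 1,1-disubstituted C7 alkene and the conjugated angelate alkenes react far more slowly and the near-neutral pH spares the esters and the chlorohydrin.

**Compound list**

1 | 2-deoxy-D-ribose | O=CC[C@H](O)[C@H](O)CO | starting material
2 | 2-deoxy-D-ribono-1,4-lactone | O=C1C[C@H](O)[C@@H](CO)O1 | intermediate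
3 | (4S,5R)-4-(tert-butyldimethylsilyloxy)-5-[(tert-butyldimethylsilyloxy)methyl]oxolan-2-one | O=C1C[C@H](O[Si](C)(C)C(C)(C)C)[C@@H](CO[Si](C)(C)C(C)(C)C)O1 | intermediate
4 | allyl bromide | C=CCBr | starting material
5 | lithium enolate of 3 | [Li]OC1=C[C@H](O[Si](C)(C)C(C)(C)C)[C@@H](CO[Si](C)(C)C(C)(C)C)O1 | intermediate
6 | (3S,4S,5R)-3-allyl-4-(tert-butyldimethylsilyloxy)-5-[(tert-butyldimethylsilyloxy)methyl]oxolan-2-one | O=C1[C@@H](CC=C)[C@H](O[Si](C)(C)C(C)(C)C)[C@@H](CO[Si](C)(C)C(C)(C)C)O1 | intermediate
7 | (3S,4S,5R)-3-allyl-4-(tert-butyldimethylsilyloxy)-5-(hydroxymethyl)oxolan-2-one | O=C1[C@@H](CC=C)[C@H](O[Si](C)(C)C(C)(C)C)[C@@H](CO)O1 | intermediate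
8 | (2S,3S,4S)-4-allyl-3-(tert-butyldimethylsilyloxy)-5-oxooxolane-2-carbaldehyde | O=C1[C@@H](CC=C)[C@H](O[Si](C)(C)C(C)(C)C)[C@@H](C=O)O1 | intermediate
9 | 5-(1-hydroxyethyl) lactone, carbinol epimers | O=C1[C@@H](CC=C)[C@H](O[Si](C)(C)C(C)(C)C)[C@@H](C(C)O)O1 | intermediate
10 | (3S,4S,5S)-5-acetyl-3-allyl-4-(tert-butyldimethylsilyloxy)oxolan-2-one | O=C1[C@@H](CC=C)[C@H](O[Si](C)(C)C(C)(C)C)[C@@H](C(C)=O)O1 | intermediate
11 | (3S,4S,5R)-3-allyl-4-(tert-butyldimethylsilyloxy)-5-(prop-1-en-2-yl)oxolan-2-one | O=C1[C@@H](CC=C)[C@H](O[Si](C)(C)C(C)(C)C)[C@@H](C(C)=C)O1 | intermediate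
12 | (1S,5R,8S)-8-(tert-butyldimethylsilyloxy)-4-methyl-6-oxabicyclo[3.2.1]oct-3-en-7-one | O=C1O[C@@H]2C(C)=CC[C@H]1[C@@H]2O[Si](C)(C)C(C)(C)C | intermediate
13 | cyclohexene Weinreb amide (C1 amide, C2 OTBS, C3 OH all cis; C4=C5) | CON(C)C(=O)[C@H]1CC=C(C)[C@@H](O)[C@H]1O[Si](C)(C)C(C)(C)C | intermediate
14 | C4–C5 epoxy alcohol, epoxide cis to C3 OH | CON(C)C(=O)[C@H]1C[C@H]2O[C@@]2(C)[C@@H](O)[C@H]1O[Si](C)(C)C(C)(C)C | intermediate
15 | chlorohydrin (C5 Cl, C4 OH, C3 OH) Weinreb amide | CON(C)C(=O)[C@H]1C[C@H](Cl)[C@@](C)(O)[C@@H](O)[C@H]1O[Si](C)(C)C(C)(C)C | intermediate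
16 | C3/C4 acetonide of 15 | CON(C)C(=O)[C@H]1C[C@H](Cl)[C@@]2(C)OC(C)(C)O[C@H]2[C@H]1O[Si](C)(C)C(C)(C)C | intermediate
17 | C1 methyl ketone | CC(=O)[C@H]1C[C@H](Cl)[C@@]2(C)OC(C)(C)O[C@H]2[C@H]1O[Si](C)(C)C(C)(C)C | intermediate
18 | potassium enolate of 17 | C=C(O[K])[C@H]1C[C@H](Cl)[C@@]2(C)OC(C)(C)O[C@H]2[C@H]1O[Si](C)(C)C(C)(C)C | intermediate
19 | C7 alkenyl triflate | C=C(OS(=O)(=O)C(F)(F)F)[C@H]1C[C@H](Cl)[C@@]2(C)OC(C)(C)O[C@H]2[C@H]1O[Si](C)(C)C(C)(C)C | intermediate
20 | 4-methylpent-3-en-1-ol | CC(C)=CCCO | starting material
21 | 4-methylpent-3-enal | CC(C)=CCC=O | intermediate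
22 | alkenylchromium dichloride from 19 | C=C([Cr](Cl)Cl)[C@H]1C[C@H](Cl)[C@@]2(C)OC(C)(C)O[C@H]2[C@H]1O[Si](C)(C)C(C)(C)C | intermediate
23 | C8 allylic alcohol, both epimers | C=C(C(O)CC=C(C)C)[C@H]1C[C@H](Cl)[C@@]2(C)OC(C)(C)O[C@H]2[C@H]1O[Si](C)(C)C(C)(C)C | intermediate
24 | C8 enone | C=C(C(=O)CC=C(C)C)[C@H]1C[C@H](Cl)[C@@]2(C)OC(C)(C)O[C@H]2[C@H]1O[Si](C)(C)C(C)(C)C | intermediate
25 | (8S)-allylic alcohol | C=C([C@H](CC=C(C)C)O)[C@H]1C[C@H](Cl)[C@@]2(C)OC(C)(C)O[C@H]2[C@H]1O[Si](C)(C)C(C)(C)C | intermediate
26 | triol (C3, C4, C8 OH), C2 OTBS | C=C([C@H](CC=C(C)C)O)[C@H]1C[C@H](Cl)[C@@](C)(O)[C@@H](O)[C@H]1O[Si](C)(C)C(C)(C)C | intermediate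
27 | C3,C8-bis-angelate, C2 OTBS | C=C([C@H](CC=C(C)C)OC(=O)/C(C)=C\C)[C@H]1C[C@H](Cl)[C@@](C)(O)[C@@H](OC(=O)/C(C)=C\C)[C@H]1O[Si](C)(C)C(C)(C)C | intermediate
28 | C3,C8-bis-angelate, C2 OH | C=C([C@H](CC=C(C)C)OC(=O)/C(C)=C\C)[C@H]1C[C@H](Cl)[C@@](C)(O)[C@@H](OC(=O)/C(C)=C\C)[C@H]1O | intermediate
29 | C2 acetate with C10=C11 alkene | C=C([C@H](CC=C(C)C)OC(=O)/C(C)=C\C)[C@H]1C[C@H](Cl)[C@@](C)(O)[C@@H](OC(=O)/C(C)=C\C)[C@H]1OC(C)=O | intermediate
30 | CNP0313121.1 | C=C([C@H](C[C@@H]1OC1(C)C)OC(=O)/C(C)=C\C)[C@H]1C[C@H](Cl)[C@@](C)(O)[C@@H](OC(=O)/C(C)=C\C)[C@H]1OC(C)=O | target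

Total step count: 24
Longest linear sequence: 23 (steps 1–15 and 17–24, from 1 to 30; step 16 is the side branch)

**Steps most likely to fail**

Step 9. The alkylidene formed at the allyl group may find intermolecular partners faster than it reaches the hindered isopropenyl group across the lactone, so that oligomerisation or alkene isomerisation competes with closure of the bridged ring. The fallback sets out from 11 and releases the tether first: aminolysis with MeNH(OMe)·HCl and AlMe3 would give the open-chain hydroxy Weinreb amide F1, a 1,7-diene with a free allylic hydroxyl. Its unconstrained ring-closing metathesis with the same second-generation Grubbs catalyst would close the cyclohexene directly, and the route is rejoined at 13.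

Step 12. Chloride may open the epoxide at the tertiary C4 through a loose, cation-like transition state instead of at C5, or the C3 hydroxyl may close back onto the amide under Ti(OiPr)4. The fallback sets out from 14 and reverses the electronic bias: Dess–Martin oxidation of the C3 hydroxyl would give the α,β-epoxy ketone F2. In F2 the carbonyl forbids positive charge at the quaternary C4, so chloride (LiCl, AcOH, THF) should enter at C5 with inversion and give the β-chloro α-hydroxy ketone F3. Reduction with NaBH4 in MeOH at −40 °C, by axial hydride delivery to the face away from the two flanking axial oxygen substituents, should return the equatorial C3 hydroxyl cis to the C4 hydroxyl, and the route is rejoined at 15.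

Step 21. Acylation of the hindered C3 hydroxyl may stall, and forcing it may cause Z-to-E isomerisation of the angeloyl group to the tigloyl group. The fallback sets out from 26 and builds the Z-alkene on the substrate: Steglich esterification (DCC, DMAP) with 2-[bis(2,2,2-trifluoroethoxy)phosphoryl]propanoic acid, which has no alkene geometry to lose, would give the bis(phosphonopropionate) F4. A double Still–Gennari olefination with acetaldehyde (KHMDS, 18-crown-6, THF, −78 °C, base limited to the two phosphonates) should form both (Z)-2-methylbut-2-enoates, and the route is rejoined at 27.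

**Further compounds**

F1 | step 9 | open-chain hydroxy Weinreb amide, (2S,3S,4R)-2-allyl-3-(tert-butyldimethylsilyloxy)-4-hydroxy-N-methoxy-N,5-dimethylhex-5-enamide | CON(C)C(=O)[C@@H](CC=C)[C@H](O[Si](C)(C)C(C)(C)C)[C@@H](C(C)=C)O
F2 | step 12 | α,β-epoxy ketone (C3 ketone of 14) | CON(C)C(=O)[C@H]1C[C@H]2O[C@@]2(C)C(=O)[C@H]1O[Si](C)(C)C(C)(C)C
F3 | step 12 | β-chloro α-hydroxy ketone (C3 ketone of 15) | CON(C)C(=O)[C@H]1C[C@H](Cl)[C@@](C)(O)C(=O)[C@H]1O[Si](C)(C)C(C)(C)C
F4 | step 21 | C3,C8-bis{2-[bis(2,2,2-trifluoroethoxy)phosphoryl]propanoate} of 26 | C=C([C@H](CC=C(C)C)OC(=O)C(C)P(=O)(OCC(F)(F)F)OCC(F)(F)F)[C@H]1C[C@H](Cl)[C@@](C)(O)[C@@H](OC(=O)C(C)P(=O)(OCC(F)(F)F)OCC(F)(F)F)[C@H]1O[Si](C)(C)C(C)(C)C
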